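**Plan**

- Numbering: side chain C1′ (ring CH2) to C15′. The quinone is carried as its 2,5-dimethoxy-4-methylphenyl ether and unveiled last. The target is read as 10′R,11′S, the anti-diol monoacetate of an E-olefin.
- Cuts (retro): ring C=O to OMe; the O-acetyl group; C5′–C6′ together with C7′–CH3 (C13 alkynediol + Me–Al + C15 primary iodide); C1′–C2′ together with C3′–CH3 (benzylic chloride + but-3-yn-1-ol + Me–Al); C8′–C9′ (epoxygeranyl C1 + propargyl anion).
- Forward: geraniol → 2,3-epoxide → C8′–C9′ alkylation → terminal alkyne → anti-diol. Separately, arene → benzylic chloride → homoallylic alcohol → iodide. Then union at C5′–C6′, O-acetylation at C10′, and oxidation to the quinone.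
- Stereochemistry: C10′ from Sharpless epoxidation of geraniol with D-(−)-tartrate. C11′ by inversion at the tertiary epoxide carbon on acid-catalysed anti-hydration. Both E-olefins (C2′=C3′, C6′=C7′) from syn methylalumination of terminal alkynes followed by stereoretentive coupling. C14′=C15′ comes from geraniol.
- Enabling feature: C6′ is the hydrogen-bearing end of an E-trisubstituted olefin whose C7′ methyl is cis to C5′, and C5′ is an unbranched primary CH2. This is the imprint of syn Me–metal addition to a terminal alkyne C6′≡C7′ followed by retentive sp2–sp3 coupling. The benzoquinone ring takes no part and is masked as the dimethyl ether.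

Key step: step 8

Remark: in the final Ce(IV) oxidation the two carbonyl oxygens are taken to come from water, the methoxy groups leaving as methanol.

Step 1
Reactants: 1 geraniol
Product: 2 [(2R,3R)-3-methyl-3-(4-methylpent-3-en-1-yl)oxiran-2-yl]methanol
Conditions: t-BuOOH, Ti(OiPr)4 (cat.), D-(−)-diethyl tartrate (cat.), 4 Å MS, CH2Cl2, −20 °C
Reagents that add atoms: tert-butyl hydroperoxide, CC(C)(C)OO
Why: Sharpless asymmetric epoxidation: the allylic hydroxyl binds the titanium–tartrate catalyst, so only the C2=C3 olefin is oxidised (the isopropylidene olefin is left) and D-(−)-diethyl tartrate should deliver the (2R,3R)-epoxide, which sets the future C10′ as R under catalyst control.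

Step 2
Reactants: 2 [(2R,3R)-3-methyl-3-(4-methylpent-3-en-1-yl)oxiran-2-yl]methanol; 3 1-(trimethylsilyl)propyne
Product: 6 trimethyl{4-[(2R,3R)-3-methyl-3-(4-methylpent-3-en-1-yl)oxiran-2-yl]but-1-yn-1-yl}silane, via epoxy triflate 4 (not isolated), via lithiated silylpropyne 5 (not isolated)
Conditions: 2, n-BuLi, Et2O, −78 °C, then Tf2O, −78 °C; 3, n-BuLi, THF, −78 → −20 °C; solutions combined at −78 °C
Reagents that add atoms: none
Why: SN2 alkylation of a propargylic organolithium with a primary triflate at −78 °C forms C8′–C9′; the hindered trisubstituted epoxide should not compete at this temperature, neither stereocentre is touched, and the silyl group steers attack to the propargylic rather than the allenic terminus.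

Step 3
Reactants: 6 trimethyl{4-[(2R,3R)-3-methyl-3-(4-methylpent-3-en-1-yl)oxiran-2-yl]but-1-yn-1-yl}silane
Product: 7 (2R,3R)-3-(but-3-yn-1-yl)-2-methyl-2-(4-methylpent-3-en-1-yl)oxirane
Conditions: K2CO3 (cat.), MeOH, rt
Reagents that add atoms: none
Why: Base-catalysed methanolysis of the C(sp)–Si bond (protodesilylation) frees the terminal alkyne, and the epoxide is stable to carbonate in methanol at room temperature.

Step 4
Reactants: 7 (2R,3R)-3-(but-3-yn-1-yl)-2-methyl-2-(4-methylpent-3-en-1-yl)oxirane
Product: 8 (5R,6S)-6,10-dimethylundec-9-en-1-yne-5,6-diol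
Conditions: HClO4 (cat., dilute aq.), THF/H2O, 0 °C
Reagents that add atoms: water, O
Why: Acid-catalysed anti-hydration of a trisubstituted epoxide (borderline SN2 ring opening): water attacks the protonated epoxide at the tertiary carbon with inversion (C11′ R → S) while the C10′–O bond is kept, giving the anti diol; the tertiary-site preference is what transfers the enantiopurity, and cold dilute acid should leave the isopropylidene olefin and the alkyne alone.

Step 5
Reactants: 9 2,5-dimethoxytoluene
Product: 10 1-(chloromethyl)-2,5-dimethoxy-4-methylbenzene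
Conditions: (CH2O)n, conc. HCl/HCl (g), 1,4-dioxane, rt
Reagents that add atoms: formaldehyde (as paraformaldehyde), C=O; hydrogen chloride, Cl
Why: Blanc chloromethylation (electrophilic aromatic substitution): C4 is ortho to a methoxy group, para to the methyl group and the least hindered activated position, so the hydroxymethyl cation equivalent should enter there and be converted into the benzylic chloride.

Step 6
Reactants: 11 but-3-yn-1-ol; 10 1-(chloromethyl)-2,5-dimethoxy-4-methylbenzene
Product: 13 (E)-5-(2,5-dimethoxy-4-methylphenyl)-3-methylpent-3-en-1-ol, via alkenylalane 12 (not isolated)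
Conditions: Me3Al (3 equiv), Cp2ZrCl2 (0.25 equiv), CH2Cl2, 0 °C → rt; volatiles removed; 10, Ni(PPh3)4 (cat.), THF, rt; aq. Rochelle salt
Reagents that add atoms: trimethylaluminium, C[Al](C)C
Why: Zirconium-catalysed carboalumination (Negishi carboalumination) adds Me–Al syn and regioselectively across the terminal alkyne (hydroxyl masked as aluminium alkoxide), and Ni(0)-catalysed cross-coupling of the alkenylalane with the benzylic chloride proceeds with retention, fixing the E C2′=C3′ olefin.

Step 7
Reactants: 13 (E)-5-(2,5-dimethoxy-4-methylphenyl)-3-methylpent-3-en-1-ol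
Product: 14 1-[(E)-5-iodo-3-methylpent-2-en-1-yl]-2,5-dimethoxy-4-methylbenzene
Conditions: I2, PPh3, imidazole, CH2Cl2, 0 °C → rt
Reagents that add atoms: iodine, II
Why: Appel-type iodination: the alkoxyphosphonium ion of the primary alcohol is displaced by iodide in an SN2 step under buffered conditions that leave the olefin and the arene untouched.

Step 8
Reactants: 8 (5R,6S)-6,10-dimethylundec-9-en-1-yne-5,6-diol; 14 1-[(E)-5-iodo-3-methylpent-2-en-1-yl]-2,5-dimethoxy-4-methylbenzene
Product: 17 (2E,6E,10R,11S)-1-(2,5-dimethoxy-4-methylphenyl)-3,7,11,15-tetramethylhexadeca-2,6,14-triene-10,11-diol, via alkenylalane 15 (not isolated), via alkenylzinc chloride 16 (not isolated)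
Conditions: 8, Me3Al (4 equiv), Cp2ZrCl2 (0.3 equiv), CH2Cl2, 0 °C → rt; volatiles removed; ZnCl2 (1.5 equiv), THF, 0 °C; 14 (0.8 equiv), Pd2(dba)3 (2 mol %), PCyp3 (8 mol %), N-methylimidazole, THF/NMP, 60 °C; aq. Rochelle salt
Reagents that add atoms: trimethylaluminium, C[Al](C)C
Why: Proposed new method: Cp2ZrCl2/Me3Al adds Me–Al syn across the terminal alkyne of 8 (Me to C7′, Al to C6′, the two hydroxyls being masked in situ as aluminium alkoxides), Al→Zn exchange gives the (E)-alkenylzinc with retention, and an electron-rich L2Pd(0) (L = PCyp3) takes up the primary iodide 14 by SN2-type oxidative addition, transmetalates and reductively eliminates with retention at C6′, so that the C7′ methyl, the C6′=C7′ geometry and the C5′–C6′ bond all arise in one flask. The closest known reaction types are the zirconium-catalysed carboalumination/Pd–Zn cross-coupling of alkenylalanes with sp2 and benzylic halides and the Pd/trialkylphosphine Negishi coupling of alkenylzinc halides with β-hydrogen-bearing primary alkyl halides; their merger on a carboalumination-derived alkenylmetal is the untested part. No ring is closed and no stereocentre is created; the only stereochemical element formed, the E olefin, is fixed by syn carbometalation and by stereoretentive transmetalation and reductive elimination. The step needs regioselective methylmetalation (secured by the unhindered terminal alkyne, the trisubstituted olefins being inert), alkenyl-over-methyl transfer (alkenyl groups leave Al and Zn faster) and coupling faster than β-hydride elimination from the homoallylpalladium intermediate (bulky electron-rich PCyp3 and N-methylimidazole-accelerated transmetalation).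

Step 9
Reactants: 17 (2E,6E,10R,11S)-1-(2,5-dimethoxy-4-methylphenyl)-3,7,11,15-tetramethylhexadeca-2,6,14-triene-10,11-diol
Product: 18 (2E,6E,10R,11S)-1-(2,5-dimethoxy-4-methylphenyl)-11-hydroxy-3,7,11,15-tetramethylhexadeca-2,6,14-trien-10-yl acetate
Conditions: Ac2O, pyridine, DMAP (cat.), CH2Cl2, 0 °C → rt
Reagents that add atoms: acetic anhydride, CC(=O)OC(C)=O
Why: DMAP-catalysed acylation should be selective for the secondary C10′ hydroxyl because the tertiary C11′ hydroxyl is too hindered to be acetylated under these mild conditions, and no stereocentre is affected.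

Step 10
Reactants: 18 (2E,6E,10R,11S)-1-(2,5-dimethoxy-4-methylphenyl)-11-hydroxy-3,7,11,15-tetramethylhexadeca-2,6,14-trien-10-yl acetate
Product: 19 chabrolobenzoquinone H, (2E,6E,10R,11S)-11-hydroxy-3,7,11,15-tetramethyl-1-(4-methyl-3,6-dioxocyclohexa-1,4-dien-1-yl)hexadeca-2,6,14-trien-10-yl acetate
Conditions: (NH4)2Ce(NO3)6 (2.5 equiv), MeCN/H2O, 0 °C, short contact time
Reagents that add atoms: water, O
Why: Oxidative demethylation with Ce(IV): single-electron oxidation of the electron-rich dimethoxyarene, capture of the radical cation by water and loss of methanol should give the 1,4-benzoquinone much faster than any oxidation of the isolated olefins, the acetate or the tertiary alcohol at 0 °C.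

**Compound list**

1 | geraniol, (2E)-3,7-dimethylocta-2,6-dien-1-ol | CC(C)=CCC/C(C)=C/CO | starting material
2 | [(2R,3R)-3-methyl-3-(4-methylpent-3-en-1-yl)oxiran-2-yl]methanol | OC[C@H]1O[C@]1(C)CCC=C(C)C | intermediate
3 | 1-(trimethylsilyl)propyne | CC#C[Si](C)(C)C | starting material
4 | [(2R,3R)-3-methyl-3-(4-methylpent-3-en-1-yl)oxiran-2-yl]methyl trifluoromethanesulfonate | FC(F)(F)S(=O)(=O)OC[C@H]1O[C@]1(C)CCC=C(C)C | intermediate
5 | 3-lithio-1-(trimethylsilyl)propyne | [Li]CC#C[Si](C)(C)C | intermediate
6 | trimethyl{4-[(2R,3R)-3-methyl-3-(4-methylpent-3-en-1-yl)oxiran-2-yl]but-1-yn-1-yl}silane | C[Si](C)(C)C#CCC[C@H]1O[C@]1(C)CCC=C(C)C | intermediate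
7 | (2R,3R)-3-(but-3-yn-1-yl)-2-methyl-2-(4-methylpent-3-en-1-yl)oxirane | C#CCC[C@H]1O[C@]1(C)CCC=C(C)C | intermediate
8 | (5R,6S)-6,10-dimethylundec-9-en-1-yne-5,6-diol | O[C@H](CCC#C)[C@@](C)(O)CCC=C(C)C | intermediate
9 | 2,5-dimethoxytoluene | COc1ccc(OC)c(C)c1 | starting material
10 | 1-(chloromethyl)-2,5-dimethoxy-4-methylbenzene | COc1cc(CCl)c(OC)cc1C | intermediate
11 | but-3-yn-1-ol | C#CCCO | starting material
12 | [(E)-4-(dimethylalumanyloxy)-2-methylbut-1-en-1-yl]dimethylalumane | C[Al](C)/C=C(\C)CCO[Al](C)C | intermediate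
13 | (E)-5-(2,5-dimethoxy-4-methylphenyl)-3-methylpent-3-en-1-ol | COc1cc(C/C=C(\C)CCO)c(OC)cc1C | intermediate
14 | 1-[(E)-5-iodo-3-methylpent-2-en-1-yl]-2,5-dimethoxy-4-methylbenzene | COc1cc(C/C=C(\C)CCI)c(OC)cc1C | intermediate
15 | (1E,5R,6S)-1-(dimethylalumanyl)-5,6-bis(dimethylalumanyloxy)-2,6,10-trimethylundeca-1,9-diene | C[Al](C)/C=C(\C)CC[C@@H](O[Al](C)C)[C@@](C)(O[Al](C)C)CCC=C(C)C | intermediate
16 | (1E,5R,6S)-1-(chlorozincio)-5,6-bis(dimethylalumanyloxy)-2,6,10-trimethylundeca-1,9-diene | Cl[Zn]/C=C(\C)CC[C@@H](O[Al](C)C)[C@@](C)(O[Al](C)C)CCC=C(C)C | intermediate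
17 | (2E,6E,10R,11S)-1-(2,5-dimethoxy-4-methylphenyl)-3,7,11,15-tetramethylhexadeca-2,6,14-triene-10,11-diol | O[C@H](CC/C(C)=C/CC/C(C)=C/Cc1cc(OC)c(C)cc1OC)[C@@](C)(O)CCC=C(C)C | intermediate
18 | (2E,6E,10R,11S)-1-(2,5-dimethoxy-4-methylphenyl)-11-hydroxy-3,7,11,15-tetramethylhexadeca-2,6,14-trien-10-yl acetate | CC(=O)O[C@H](CC/C(C)=C/CC/C(C)=C/Cc1cc(OC)c(C)cc1OC)[C@@](C)(O)CCC=C(C)C | intermediate
19 | chabrolobenzoquinone H | CC(=O)O[C@H](CC/C(C)=C/CC/C(C)=C/CC1=CC(=O)C(C)=CC1=O)[C@@](C)(O)CCC=C(C)C | target

**Totals**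

Total step count: 10. Longest linear sequence: 7 steps (geraniol 1 to 19 through steps 1, 2, 3, 4, 8, 9, 10).

**Steps most likely to fail**

1. Step 8 (Proposed new method). What may go wrong: β-hydride elimination from the homoallylpalladium iodide to a conjugated diene, transfer of methyl instead of alkenyl from aluminium or zinc, or slow transmetalation in the presence of the aluminium alkoxides. The fallback sets out from 8 and 14 and rejoins the route at 17, using known chemistry only. The methylalumination of 8 is run as in step 8 but quenched with iodine (THF, −30 °C) to give (1E,5R,6S)-1-iodo-2,6,10-trimethylundeca-1,9-diene-5,6-diol F1. Iodide 14 is converted by iodine–lithium exchange (t-BuLi, Et2O, −78 °C) and addition of B-methoxy-9-BBN into lithium B-methoxy-B-[(E)-5-(2,5-dimethoxy-4-methylphenyl)-3-methylpent-3-en-1-yl]-9-borabicyclo[3.3.1]nonan-9-uide F2. F2 is coupled with F1 under Pd(dppf)Cl2, AsPh3 and Cs2CO3 in DMF/THF/H2O at rt (B-alkyl Suzuki–Miyaura coupling, tolerant of the free diol, retention at the alkenyl iodide) to give 17.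

2. Step 2. What may go wrong: attack of the organolithium on the epoxide, ionisation or rearrangement of the epoxy triflate before it is consumed, and alkylation at the allenic terminus of the lithiated silylpropyne. The fallback sets out from 2 and rejoins at 8, replacing steps 2 to 4 by opening of a terminal epoxide. Alcohol 2 is mesylated (MsCl, Et3N, CH2Cl2, −10 °C) to [(2R,3R)-3-methyl-3-(4-methylpent-3-en-1-yl)oxiran-2-yl]methyl methanesulfonate F3. Acid-catalysed anti-hydration at the tertiary carbon (HClO4 cat., THF/H2O, 0 °C) gives (2R,3S)-2,3-dihydroxy-3,7-dimethyloct-6-en-1-yl methanesulfonate F4. Brief treatment with K2CO3 in MeOH at 0 °C closes the terminal epoxide (2S)-6-methyl-2-[(2R)-oxiran-2-yl]hept-5-en-2-ol F5. Opening at the terminal carbon with 5 (excess, BF3·OEt2, THF, −78 °C) gives (5R,6S)-6,10-dimethyl-1-(trimethylsilyl)undec-9-en-1-yne-5,6-diol F6, and K2CO3 in MeOH gives 8.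

3. Step 10. What may go wrong: over-oxidation of the side chain, or acid-promoted addition of the C11′ hydroxyl to the C14′=C15′ olefin in the strongly acidic Ce(IV) medium. The fallback sets out from 17 and rejoins at 19, separating oxidation from unmasking. Anodic oxidation of 17 in methanol (Pt anode, KOH/MeOH, 0 °C, constant current) gives the quinone bis(dimethyl ketal) (2E,6E,10R,11S)-3,7,11,15-tetramethyl-1-(3,3,6,6-tetramethoxy-4-methylcyclohexa-1,4-dien-1-yl)hexadeca-2,6,14-triene-10,11-diol F7. Acetylation as in step 9 gives (2E,6E,10R,11S)-11-hydroxy-3,7,11,15-tetramethyl-1-(3,3,6,6-tetramethoxy-4-methylcyclohexa-1,4-dien-1-yl)hexadeca-2,6,14-trien-10-yl acetate F8. Brief hydrolysis with dilute aqueous acid in acetone at 0 °C releases the quinone 19.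

Further compounds
F1 | step 8 | (1E,5R,6S)-1-iodo-2,6,10-trimethylundeca-1,9-diene-5,6-diol | I/C=C(\C)CC[C@@H](O)[C@@](C)(O)CCC=C(C)C
F2 | step 8 | lithium B-methoxy-B-[(E)-5-(2,5-dimethoxy-4-methylphenyl)-3-methylpent-3-en-1-yl]-9-borabicyclo[3.3.1]nonan-9-uide | [Li+].CO[B-]1(CC/C(C)=C/Cc2cc(OC)c(C)cc2OC)C2CCCC1CCC2
F3 | step 2 | [(2R,3R)-3-methyl-3-(4-methylpent-3-en-1-yl)oxiran-2-yl]methyl methanesulfonate | CS(=O)(=O)OC[C@H]1O[C@]1(C)CCC=C(C)C
F4 | step 2 | (2R,3S)-2,3-dihydroxy-3,7-dimethyloct-6-en-1-yl methanesulfonate | CS(=O)(=O)OC[C@@H](O)[C@@](C)(O)CCC=C(C)C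
F5 | step 2 | (2S)-6-methyl-2-[(2R)-oxiran-2-yl]hept-5-en-2-ol | C1O[C@H]1[C@@](C)(O)CCC=C(C)C
F6 | step 2 | (5R,6S)-6,10-dimethyl-1-(trimethylsilyl)undec-9-en-1-yne-5,6-diol | C[Si](C)(C)C#CCC[C@@H](O)[C@@](C)(O)CCC=C(C)C
F7 | step 10 | (2E,6E,10R,11S)-3,7,11,15-tetramethyl-1-(3,3,6,6-tetramethoxy-4-methylcyclohexa-1,4-dien-1-yl)hexadeca-2,6,14-triene-10,11-diol | O[C@H](CC/C(C)=C/CC/C(C)=C/CC1=CC(OC)(OC)C(C)=CC1(OC)OC)[C@@](C)(O)CCC=C(C)C
F8 | step 10 | (2E,6E,10R,11S)-11-hydroxy-3,7,11,15-tetramethyl-1-(3,3,6,6-tetramethoxy-4-methylcyclohexa-1,4-dien-1-yl)hexadeca-2,6,14-trien-10-yl acetate | CC(=O)O[C@H](CC/C(C)=C/CC/C(C)=C/CC1=CC(OC)(OC)C(C)=CC1(OC)OC)[C@@](C)(O)CCC=C(C)C
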